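Ring C is disconnected at O1–C8a, C4–C4a and O1–C2, which reduces the flavone to 3,5-dimethoxybenzyne and an arylpropiolic acid. The key step exploits the fact that the adjacent ring A carbons C8a and C4a bear O1 and the C4 carbonyl, with the C5 oxygen beside C4a: exactly what a 3-alkoxyaryne delivers when it inserts into a carboxylic acid C–O bond. One operation forms both ring A bonds and then closes ring C by oxa-Michael addition. The precursors are a silylaryl triflate from 3,5-dimethoxyphenol and a 3-arylpropiolic acid whose 4'-oxygen is a tosylate, chosen to outlast fluoride and BCl3 so that the prenyl group can be moved from O5 to C8 without reprotection.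

Key step: step 7

Assumption: an aryl tosylate tolerates CsF in THF at 125 °C, as it tolerates fluoride and carbonate bases in cross-coupling at comparable temperatures. Flavone numbering is used (ring C: O1, C2–C4; ring A: C4a, C5–C8, C8a; ring B primed). Eu(fod)3 denotes Eu(C10H10F7O2)3, the tris(6,6,7,7,8,8,8-heptafluoro-2,2-dimethyloctane-3,5-dionate) of trivalent europium.

**Ring A fragment (aryne precursor)**

Step 1
Reactants: 1 3,5-dimethoxyphenol
Product: 2 3,5-dimethoxyphenyl N-isopropylcarbamate
Conditions: i-PrNCO, Et3N (cat.), CH2Cl2, rt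
Reagents that add atoms: isopropyl isocyanate, CC(C)N=C=O
Why: Base-catalysed addition of the phenol to the isocyanate (carbamoylation) installs a secondary carbamate that is a strong ortho-directing group and can later be removed under mild base.

Step 2
Reactants: 2 3,5-dimethoxyphenyl N-isopropylcarbamate
Product: 5 3,5-dimethoxy-2-(trimethylsilyl)phenyl N-isopropylcarbamate, via N-silyl carbamate 3 (not isolated), via bis-silyl carbamate 4 (not isolated)
Conditions: TBSOTf, TMEDA, Et2O, 0 °C → rt; n-BuLi, TMEDA, −78 °C; TMSCl, −78 °C → rt; aq NaHSO4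
Reagents that add atoms: chlorotrimethylsilane, C[Si](C)(C)Cl; tert-butyldimethylsilyl triflate, CC(C)(C)[Si](C)(C)OS(=O)(=O)C(F)(F)F (its silyl group is carried by 3 and 4 only)
Why: Directed ortho-metalation: transient N-silylation masks the N–H, the carbamate and the neighbouring methoxy group together direct lithiation to the carbon between them (the two such sites are equivalent by symmetry), TMSCl traps the aryllithium at −78 °C before any anionic Fries shift, and the acidic work-up removes the N-silyl group.

Step 3
Reactants: 5 3,5-dimethoxy-2-(trimethylsilyl)phenyl N-isopropylcarbamate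
Product: 7 3,5-dimethoxy-2-(trimethylsilyl)phenyl trifluoromethanesulfonate, via silylphenol 6 (not isolated)
Conditions: DBU, Et2NH, MeCN, 40 °C; then PhNTf2, rt
Reagents that add atoms: N-phenylbis(trifluoromethanesulfonimide), O=S(=O)(N(c1ccccc1)S(=O)(=O)C(F)(F)F)C(F)(F)F
Why: E1cB loss of isopropyl isocyanate from the deprotonated secondary carbamate (the isocyanate is scavenged by Et2NH) frees the phenoxide, which is triflated in the same flask by the mild triflyl donor, so the desilylation-prone phenol is never handled.

**Ring B fragment (arylpropiolic acid)**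

Step 4
Reactants: 8 4-bromo-3-methoxyphenol
Product: 9 4-bromo-3-methoxyphenyl 4-methylbenzenesulfonate
Conditions: TsCl, Et3N, DMAP (cat.), CH2Cl2, 0 °C → rt
Reagents that add atoms: 4-methylbenzenesulfonyl chloride, Cc1ccc(cc1)S(Cl)(=O)=O
Why: O-Sulfonylation of the phenol gives an aryl tosylate that is inert to palladium/triphenylphosphine catalysis, fluoride, BCl3, Mitsunobu conditions and Lewis acids, yet is cleaved by hydroxide at the end.

Step 5
Reactants: 9 4-bromo-3-methoxyphenyl 4-methylbenzenesulfonate; 10 trimethylsilylacetylene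
Product: 11 3-methoxy-4-[(trimethylsilyl)ethynyl]phenyl 4-methylbenzenesulfonate
Conditions: PdCl2(PPh3)2 (cat.), CuI (cat.), Et3N, THF, 60 °C, sealed vessel
Reagents that add atoms: none
Why: Sonogashira coupling, in which the C–Br bond undergoes oxidative addition while the aryl C–OTs bond is untouched with triphenylphosphine ligands, and the silyl cap prevents double coupling.

Step 6
Reactants: 11 3-methoxy-4-[(trimethylsilyl)ethynyl]phenyl 4-methylbenzenesulfonate
Product: 12 3-[2-methoxy-4-(tosyloxy)phenyl]prop-2-ynoic acid
Conditions: CsF, CO2 (1 atm), DMSO, rt; then 1 M HCl, 0 °C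
Reagents that add atoms: carbon dioxide, O=C=O
Why: Fluoride-mediated desilylative carboxylation of an alkynylsilane: fluoride activates the C–Si bond, CO2 captures the alkynyl nucleophile as the cesium propiolate, and cold acidification gives the acid without decarboxylation.

**Union and endgame**

Step 7
Reactants: 7 3,5-dimethoxy-2-(trimethylsilyl)phenyl trifluoromethanesulfonate; 12 3-[2-methoxy-4-(tosyloxy)phenyl]prop-2-ynoic acid
Product: 15 5,7-dimethoxy-2-[2-methoxy-4-(tosyloxy)phenyl]-4H-chromen-4-one, via 3,5-dimethoxybenzyne 13 (not isolated), via hydroxyaryl ynone 14 (not isolated)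
Conditions: 7 (1.5 equiv), CsF (4 equiv), THF, 125 °C, sealed tube
Reagents that add atoms: none
Why: Fluoride attacks silicon of 7 and the ortho triflate departs to give aryne 13; the carboxylate of 12 bonds through oxygen to the aryne terminus meta to the 3-methoxy group, and the resulting aryl anion, ortho to that methoxy group, adds to the carbonyl of the aryl ester it has just created, so the strained four-membered adduct opens to the ortho-acyl phenoxide of 14 (net aryne insertion into the acid C–O bond, forming C8a–O1 and C4a–C4). The closest known reaction type is the fluoride-induced insertion of arynes into the C–O bond of carboxylic acids to give ortho-hydroxyaryl ketones, which with arylpropiolic acids runs on to flavones. Ring C closes by 6-endo-dig oxa-Michael addition of the phenoxide oxygen to the alkyne carbon bearing ring B (O1–C2), followed by protonation at C3. No stereocentre is formed. The step needs regioselective addition to the unsymmetrical aryne, secured by the inductively withdrawing methoxy group beside the triple bond, and it needs acyl transfer to outrun protonation of the aryl anion, which the high temperature and aprotic medium favour. It also needs 6-endo rather than 5-exo closure, which the polarised ynone provides by making the β-carbon the electrophilic site.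

Step 8
Reactants: 15 5,7-dimethoxy-2-[2-methoxy-4-(tosyloxy)phenyl]-4H-chromen-4-one
Product: 16 5-hydroxy-7-methoxy-2-[2-methoxy-4-(tosyloxy)phenyl]-4H-chromen-4-one
Conditions: BCl3 (2 equiv), CH2Cl2, −78 → 0 °C; aq work-up
Reagents that add atoms: none
Why: Chelation-controlled demethylation: BCl3 bridges the C4 carbonyl and the peri 5-methoxy oxygen in a six-membered chelate and chloride removes only that methyl group, while the 7- and 2'-methyl ethers and the sulfonate are not activated at this temperature.

Step 9
Reactants: 16 5-hydroxy-7-methoxy-2-[2-methoxy-4-(tosyloxy)phenyl]-4H-chromen-4-one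
Product: 17 7-methoxy-2-[2-methoxy-4-(tosyloxy)phenyl]-5-[(3-methylbut-2-en-1-yl)oxy]-4H-chromen-4-one
Conditions: 3-methylbut-2-en-1-ol, PPh3, DIAD, THF, 0 °C → rt
Reagents that add atoms: 3-methylbut-2-en-1-ol, CC(C)=CCO
Why: Mitsunobu etherification, in which the only free phenol (the hydrogen-bonded 5-OH) displaces the primary allylic oxyphosphonium in an SN2 sense under neutral conditions that spare the sulfonate.

Step 10
Reactants: 17 7-methoxy-2-[2-methoxy-4-(tosyloxy)phenyl]-5-[(3-methylbut-2-en-1-yl)oxy]-4H-chromen-4-one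
Product: 20 5-hydroxy-7-methoxy-2-[2-methoxy-4-(tosyloxy)phenyl]-8-(3-methylbut-2-en-1-yl)-4H-chromen-4-one, via ortho dienone 18 (not isolated), via para dienone 19 (not isolated)
Conditions: Eu(fod)3 (10 mol%), NaHCO3, PhCl, 85 °C
Reagents that add atoms: none
Why: Lewis-acid-catalysed Claisen–Cope (para-Claisen) cascade: Eu(fod)3 chelates the C4 carbonyl and O5 and accelerates the [3,3] shift to C6, the crowded 1,1-dimethylallyl dienone (wedged between C5=O and the 7-methoxy group) relays the chain by a Cope shift to C8, and enolisation restores ring A with the linear prenyl group at C8.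

Step 11
Reactants: 20 5-hydroxy-7-methoxy-2-[2-methoxy-4-(tosyloxy)phenyl]-8-(3-methylbut-2-en-1-yl)-4H-chromen-4-one
Product: 21 target
Conditions: KOH (3 equiv), MeOH–THF–H2O, 50 °C; then dilute HCl
Reagents that add atoms: none
Why: Hydroxide attacks sulfur of the aryl sulfonate and expels the vinylogously acidic 4'-phenoxide (sulfonate ester hydrolysis), while the 5-phenoxide formed under these conditions deactivates ring C towards conjugate attack and the prenyl group and methyl ethers are inert to base.

**Compound list**

1 | 3,5-dimethoxyphenol | COc1cc(O)cc(OC)c1 | starting material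
2 | 3,5-dimethoxyphenyl N-isopropylcarbamate | COc1cc(OC)cc(OC(=O)NC(C)C)c1 | intermediate
3 | 3,5-dimethoxyphenyl N-(tert-butyldimethylsilyl)-N-isopropylcarbamate | COc1cc(OC)cc(OC(=O)N(C(C)C)[Si](C)(C)C(C)(C)C)c1 | intermediate (not isolated)
4 | 3,5-dimethoxy-2-(trimethylsilyl)phenyl N-(tert-butyldimethylsilyl)-N-isopropylcarbamate | COc1cc(OC)c([Si](C)(C)C)c(OC(=O)N(C(C)C)[Si](C)(C)C(C)(C)C)c1 | intermediate (not isolated)
5 | 3,5-dimethoxy-2-(trimethylsilyl)phenyl N-isopropylcarbamate | COc1cc(OC)c([Si](C)(C)C)c(OC(=O)NC(C)C)c1 | intermediate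
6 | 3,5-dimethoxy-2-(trimethylsilyl)phenol | COc1cc(O)c([Si](C)(C)C)c(OC)c1 | intermediate (not isolated)
7 | 3,5-dimethoxy-2-(trimethylsilyl)phenyl trifluoromethanesulfonate | COc1cc(OC)c([Si](C)(C)C)c(OS(=O)(=O)C(F)(F)F)c1 | intermediate
8 | 4-bromo-3-methoxyphenol | COc1cc(O)ccc1Br | starting material
9 | 4-bromo-3-methoxyphenyl 4-methylbenzenesulfonate | COc1cc(OS(=O)(=O)c2ccc(C)cc2)ccc1Br | intermediate
10 | trimethylsilylacetylene | C#C[Si](C)(C)C | starting material
11 | 3-methoxy-4-[(trimethylsilyl)ethynyl]phenyl 4-methylbenzenesulfonate | COc1cc(OS(=O)(=O)c2ccc(C)cc2)ccc1C#C[Si](C)(C)C | intermediate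
12 | 3-[2-methoxy-4-(tosyloxy)phenyl]prop-2-ynoic acid | COc1cc(OS(=O)(=O)c2ccc(C)cc2)ccc1C#CC(=O)O | intermediate
13 | 3,5-dimethoxybenzyne (1,2-didehydro-3,5-dimethoxybenzene) | COC1=CC(OC)=CC#C1 | intermediate (not isolated)
14 | 1-(2-hydroxy-4,6-dimethoxyphenyl)-3-[2-methoxy-4-(tosyloxy)phenyl]prop-2-yn-1-one | COc1cc(O)c(C(=O)C#Cc2ccc(OS(=O)(=O)c3ccc(C)cc3)cc2OC)c(OC)c1 | intermediate (not isolated)
15 | 5,7-dimethoxy-2-[2-methoxy-4-(tosyloxy)phenyl]-4H-chromen-4-one | COc1cc(OS(=O)(=O)c2ccc(C)cc2)ccc1-c1cc(=O)c2c(OC)cc(OC)cc2o1 | intermediate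
16 | 5-hydroxy-7-methoxy-2-[2-methoxy-4-(tosyloxy)phenyl]-4H-chromen-4-one | COc1cc(OS(=O)(=O)c2ccc(C)cc2)ccc1-c1cc(=O)c2c(O)cc(OC)cc2o1 | intermediate
17 | 7-methoxy-2-[2-methoxy-4-(tosyloxy)phenyl]-5-[(3-methylbut-2-en-1-yl)oxy]-4H-chromen-4-one | COc1cc(OS(=O)(=O)c2ccc(C)cc2)ccc1-c1cc(=O)c2c(OCC=C(C)C)cc(OC)cc2o1 | intermediate
18 | 7-methoxy-2-[2-methoxy-4-(tosyloxy)phenyl]-6-(2-methylbut-3-en-2-yl)-6H-chromene-4,5-dione (racemic ortho dienone) | C=CC(C)(C)C1C(OC)=CC2=C(C1=O)C(=O)C=C(O2)c1ccc(OS(=O)(=O)c2ccc(C)cc2)cc1OC | intermediate (not isolated)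
19 | 7-methoxy-2-[2-methoxy-4-(tosyloxy)phenyl]-8-(3-methylbut-2-en-1-yl)-8H-chromene-4,5-dione (racemic para dienone) | CC(C)=CCC1C(OC)=CC(=O)C2=C1OC(=CC2=O)c1ccc(OS(=O)(=O)c2ccc(C)cc2)cc1OC | intermediate (not isolated)
20 | 5-hydroxy-7-methoxy-2-[2-methoxy-4-(tosyloxy)phenyl]-8-(3-methylbut-2-en-1-yl)-4H-chromen-4-one | COc1cc(OS(=O)(=O)c2ccc(C)cc2)ccc1-c1cc(=O)c2c(O)cc(OC)c(CC=C(C)C)c2o1 | intermediate
21 | 5-hydroxy-2-(4-hydroxy-2-methoxyphenyl)-7-methoxy-8-(3-methylbut-2-en-1-yl)-4H-chromen-4-one | COc1cc(O)ccc1-c1cc(=O)c2c(O)cc(OC)c(CC=C(C)C)c2o1 | target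

**Step count**

Total: 11 steps (3 for the ring A fragment, 3 for the ring B fragment, the union, and 4 to the target). Longest linear sequence: 8 steps (steps 1, 2, 3, 7, 8, 9, 10, 11; the ring B branch is equally long).

**Steps most likely to fail**

1. Step 7. The aryl anion may be protonated before it transfers the acyl group, which stops the sequence at simple O-arylation. The propiolate may also decarboxylate at 125 °C before it meets the aryne, the phenoxide may close 5-exo, or fluoride may erode the sulfonate. The fallback builds ring C by carbonylative annulation instead; it sets out from 5 and 11 and returns at 15. Ipso-iododesilylation of 5 with ICl (CH2Cl2, −78 °C) should give 2-iodo-3,5-dimethoxyphenyl N-isopropylcarbamate F1, and DBU/Et2NH in MeCN should release 2-iodo-3,5-dimethoxyphenol F2. In parallel, K2CO3 in MeOH at rt should desilylate 11 to 4-ethynyl-3-methoxyphenyl 4-methylbenzenesulfonate F3. Carbonylative Sonogashira coupling of F2 with F3 (PdCl2(PPh3)2, CO balloon, Et3N, THF, 50 °C) should give ynone 14, and brief treatment with Et2NH should close it 6-endo to 15 through the enaminone.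

2. Step 10. The ortho dienone may enolise before the Cope shift and leave the 1,1-dimethylallyl group at C6, or the Lewis acid may ionise the allylic ether and return 16. The fallback replaces the sigmatropic relay with halogenation and cross-coupling; it sets out from 15 and returns at 20. Electrophilic iodination of 15 (NIS, cat. TFA, MeCN) should go to C8, the less hindered of the two activated ring A positions when O5 is methylated, and give 8-iodo-5,7-dimethoxy-2-[2-methoxy-4-(tosyloxy)phenyl]-4H-chromen-4-one F4. BCl3 as in step 8 should then give 5-hydroxy-8-iodo-7-methoxy-2-[2-methoxy-4-(tosyloxy)phenyl]-4H-chromen-4-one F5. Stille coupling of F5 with tributyl(3-methylbut-2-en-1-yl)stannane (Pd(PPh3)4, DMF, 90 °C) should deliver 20, the aryl tosylate being inert to this zerovalent palladium catalyst.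

3. Step 6. Adventitious water may protodesilylate the alkyne faster than CO2 is captured, or fluoride in DMSO may attack the sulfonate. The fallback forms the aryl–alkyne bond with the carboxyl group already in place; it sets out from 9 and returns at 12. Copper-free coupling of 9 with propiolic acid (PdCl2(PPh3)2, 1,4-bis(diphenylphosphino)butane, DBU, DMSO, 50 °C) should give 12 directly; no new compound is made.

**Further compounds**

F1 | step 7 | 2-iodo-3,5-dimethoxyphenyl N-isopropylcarbamate | COc1cc(OC)c(I)c(OC(=O)NC(C)C)c1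
F2 | step 7 | 2-iodo-3,5-dimethoxyphenol | COc1cc(O)c(I)c(OC)c1
F3 | step 7 | 4-ethynyl-3-methoxyphenyl 4-methylbenzenesulfonate | COc1cc(OS(=O)(=O)c2ccc(C)cc2)ccc1C#C
F4 | step 10 | 8-iodo-5,7-dimethoxy-2-[2-methoxy-4-(tosyloxy)phenyl]-4H-chromen-4-one | COc1cc(OS(=O)(=O)c2ccc(C)cc2)ccc1-c1cc(=O)c2c(OC)cc(OC)c(I)c2o1
F5 | step 10 | 5-hydroxy-8-iodo-7-methoxy-2-[2-methoxy-4-(tosyloxy)phenyl]-4H-chromen-4-one | COc1cc(OS(=O)(=O)c2ccc(C)cc2)ccc1-c1cc(=O)c2c(O)cc(OC)c(I)c2o1
F0 | step 6 | none | none
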